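**Retrosynthetic overview**

1. Numbering of the bicyclo[3.3.1]nonane: C1 (geranyl bridgehead next to C8Me2), C2=O, C3 (aroyl), C4 (enol), C5 (second geranyl bridgehead), C6H2, C7H (prenyl), C8Me2, C9=O (bridge); ring A = C1–C2–C3–C4–C5–C9, ring B = C1–C8–C7–C6–C5–C9.
2. Enabling feature: ring A is a cyclohexane-1,3,5-trione (a non-aromatisable acylphloroglucinol) whose carbonyl carbons C2, C4, C9 alternate with C1, C3, C5. C1 with C2 and C9 is therefore a hidden 2,2-disubstituted malonate, and C3–C4–C5 with the aroyl group is an aryl 1,3-diketone, nucleophilic at C5 and at C3.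
3. Key disconnection: C5–C9 and C2–C3 are cut together, which opens both rings and gives the acyclic diketo malonate 16. In the forward sense one base treatment closes ring B first (C5–C9) and ring A second (C2–C3); C7 is the only stereocentre carried into it.
4. 16 comes from triester 12 by crossed Claisen condensation with acetophenone 14 (C3–C4) and γ-geranylation of the diketone dianion (C5). 12 comes from aldehyde 9 by Wittig extension (C5=C6) and conjugate reduction.
5. 9 comes from imide 7. C7 is set by auxiliary-controlled prenylation, after Michael addition of acetyl imide 1 to isopropylidene malonate 2 (C7–C8) and geranylation of C1.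

Key step: step 11

Remark: the target is taken as one enol form of a rapidly equilibrating β-triketone; 16 is used as a mixture of C5 epimers, because C5 becomes planar in step 11. Atom labels C1–C9 in the Why lines are those of the target.

**Route**

Step 1
Reactants: 1 (4S)-3-acetyl-4-benzyl-1,3-oxazolidin-2-one; 2 dimethyl 2-(propan-2-ylidene)propanedioate
Product: 3 dimethyl 2-{4-[(4S)-4-benzyl-2-oxo-1,3-oxazolidin-3-yl]-2-methyl-4-oxobutan-2-yl}propanedioate
Conditions: LiN(SiMe3)2 (1.05 equiv), THF, −78 °C; then 2, −78 °C; AcOH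
Reagents that add atoms: none
Why: Michael addition of the lithium imide enolate to the doubly activated alkylidene malonate should be faster at −78 °C than deprotonation of its allylic methyl groups and is driven by formation of the stabilised malonate enolate; it forms the C7–C8 bond and the quaternary C8 and creates no stereocentre.

Step 2
Reactants: 3; 4 geranyl bromide, (2E)-1-bromo-3,7-dimethylocta-2,6-diene
Product: 5 dimethyl 2-{4-[(4S)-4-benzyl-2-oxo-1,3-oxazolidin-3-yl]-2-methyl-4-oxobutan-2-yl}-2-[(2E)-3,7-dimethylocta-2,6-dien-1-yl]propanedioate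
Conditions: NaH (1.05 equiv), DMF, 0 °C; then 4, 0 °C → rt
Reagents that add atoms: none
Why: Malonate alkylation (SN2) with a reactive allylic bromide: the malonate C–H is by far the most acidic site of 3, the E double bond of 4 is untouched, and C1 stays prochiral because its two ester groups are identical.

Step 3
Reactants: 5; 6 prenyl bromide, 1-bromo-3-methylbut-2-ene
Product: 7 dimethyl 2-[(3S)-3-{[(4S)-4-benzyl-2-oxo-1,3-oxazolidin-3-yl]carbonyl}-2,6-dimethylhept-5-en-2-yl]-2-[(2E)-3,7-dimethylocta-2,6-dien-1-yl]propanedioate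
Conditions: NaN(SiMe3)2 (1.1 equiv), THF, −78 °C; then 6 (3 equiv), −78 → −45 °C
Reagents that add atoms: none
Why: Evans-type asymmetric alkylation: the chelated Z sodium enolate is shielded on one face by the benzyl group of the (S)-auxiliary, so prenyl bromide should enter from the other face and set C7 as (S) in 7, which is the (R) centre of the target once C6 is reduced.

Step 4
Reactants: 7
Product: 8 dimethyl 2-[(2E)-3,7-dimethylocta-2,6-dien-1-yl]-2-{(3S)-3-[(ethylsulfanyl)carbonyl]-2,6-dimethylhept-5-en-2-yl}propanedioate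
Conditions: EtSH (3 equiv), n-BuLi (2.4 equiv), THF, 0 °C; then 7, 0 °C → rt; AcOH
Reagents that add atoms: ethanethiol, CCS
Why: Acyl transfer to lithium ethanethiolate cleaves the exocyclic imide carbonyl even of α-branched acyl groups without epimerisation at C7, frees the auxiliary for recovery and leaves the two neopentyl-type malonate esters untouched.

Step 5
Reactants: 8
Product: 9 dimethyl 2-[(2E)-3,7-dimethylocta-2,6-dien-1-yl]-2-[(3S)-3-formyl-2,6-dimethylhept-5-en-2-yl]propanedioate
Conditions: Et3SiH (3 equiv), 10% Pd/C (5 mol %), acetone, rt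
Reagents that add atoms: none
Why: Fukuyama reduction: palladium inserts into the C–S bond of the thioester and the silane delivers hydride, which stops at the aldehyde (a C6 alcohol would close a δ-lactone onto a malonate ester) and spares esters and trisubstituted alkenes.

Step 6
Reactants: 9; 10 methyl (triphenyl-λ5-phosphanylidene)acetate
Product: 11 dimethyl 2-[(2E)-3,7-dimethylocta-2,6-dien-1-yl]-2-{(3R)-3-[(1E)-3-methoxy-3-oxoprop-1-en-1-yl]-2,6-dimethylhept-5-en-2-yl}propanedioate
Conditions: 10 (1.5 equiv), toluene, 90 °C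
Reagents that add atoms: none
Why: Wittig olefination with a stabilised ylide gives the (E)-enoate under neutral conditions, so the hindered α-centre C7 of the aldehyde is not epimerised, and it adds C5 and C4.

Step 7
Reactants: 11
Product: 12 dimethyl 2-[(2E)-3,7-dimethylocta-2,6-dien-1-yl]-2-[(3S)-3-(3-methoxy-3-oxopropyl)-2,6-dimethylhept-5-en-2-yl]propanedioate
Conditions: Cu(OAc)2·H2O (5 mol %), 1,2-bis(diphenylphosphino)benzene (5 mol %), (HMe2Si)2O, t-BuOH, toluene, rt
Reagents that add atoms: none
Why: Copper hydride-catalysed conjugate reduction adds hydride only to the electron-poor enoate double bond and the copper enolate is protonated by t-BuOH, so the isolated trisubstituted alkenes, the hindered esters and C7 are untouched and no carbanion or radical is left at C5 that could attack the malonate or an alkene.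

Step 8
Reactants: 13 1-(3,4-dihydroxyphenyl)ethan-1-one
Product: 14 1-{3,4-bis[tri(propan-2-yl)silyloxy]phenyl}ethan-1-one
Conditions: i-Pr3SiCl (2.4 equiv), imidazole (5 equiv), DMF, 40 °C
Reagents that add atoms: chlorotri(propan-2-yl)silane, CC(C)[Si](Cl)(C(C)C)C(C)C
Why: Imidazole-promoted silylation of both phenols; the bulky triisopropylsilyl ethers are chosen because they should survive the lithium amide and alkoxide conditions of steps 9 to 11 and fall to fluoride at the end.

Step 9
Reactants: 12; 14
Product: 15 dimethyl 2-[(3S)-3-(5-{3,4-bis[tri(propan-2-yl)silyloxy]phenyl}-3,5-dioxopentyl)-2,6-dimethylhept-5-en-2-yl]-2-[(2E)-3,7-dimethylocta-2,6-dien-1-yl]propanedioate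
Conditions: 14 (2.6 equiv), LiN(SiMe3)2 (2.5 equiv), THF, −78 °C; then 12, −78 °C → rt; AcOH
Reagents that add atoms: none
Why: Crossed Claisen condensation: the acetophenone enolate, the only carbon nucleophile present (no free amide base, so C5 of 12 is not deprotonated), attacks the single unhindered ester C4 of 12 and not the two neopentyl-type malonate esters, and the diketone is protected as its lithium enolate as it forms.

Step 10
Reactants: 15; 4
Product: 16 dimethyl 2-[(3R)-3-{5-{3,4-bis[tri(propan-2-yl)silyloxy]phenyl}-2-[(2E)-3,7-dimethylocta-2,6-dien-1-yl]-3,5-dioxopentyl}-2,6-dimethylhept-5-en-2-yl]-2-[(2E)-3,7-dimethylocta-2,6-dien-1-yl]propanedioate (both epimers at C5)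
Conditions: LiN(i-Pr)2 (2.2 equiv), THF, −78 → −40 °C; then 4 (1.0 equiv), −78 °C; AcOH
Reagents that add atoms: none
Why: γ-Alkylation of a 1,3-diketone dianion: after the C3 proton the second equivalent of base can only remove a C5 proton, and the resulting more basic γ-carbanion should react with geranyl bromide at −78 °C faster than with the hindered malonate esters, at carbon and only once; the new C5 centre forms as an epimer mixture that is erased in step 11.

Step 11
Reactants: 16
Product: 18 (1S,5S,7R)-3-{3,4-bis[tri(propan-2-yl)silyloxy]benzoyl}-1,5-bis[(2E)-3,7-dimethylocta-2,6-dien-1-yl]-4-hydroxy-8,8-dimethyl-7-(3-methylbut-2-en-1-yl)bicyclo[3.3.1]non-3-ene-2,9-dione, via monocyclic triketo ester 17 (not isolated)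
Conditions: LiN(i-Pr)2 (2.5 equiv), THF, −78 → 0 °C, then 25–40 °C; AcOH, then aqueous NaH2PO4
Reagents that add atoms: none
Why: Proposed new method: the base converts 16 into its 1,3-diketone dianion (C3/C5), whose more basic γ-carbon C5 attacks one of the two diastereotopic methyl esters on C1 (6-(enolexo)-exo-trig Claisen acylation, ring B, C5–C9) to give 17, after which the C3 carbon of the remaining diketonate attacks the second, now 1,3-diaxial ester (6-(enolendo)-exo-trig Claisen closure, ring A, C2–C3) and the methoxide set free deprotonates the new triketone, which makes the sequence irreversible. The closest known reaction types are the γ-acylation of β-diketone dianions by esters, the Claisen ring closure of triketo esters to acylphloroglucinols and the Dieckmann closure of 1-acetyl-3-carbomethoxycyclohexanones to bicyclo[3.3.1]nonane-2,4,9-triones; new is their tandem use on a geminal diester, so that an open chain gives the bridged bicycle in one operation. The C7 centre from step 3 is the only control element: ring B should close through a chair with the C7 prenyl and both geranyl groups equatorial and the spectator ester and the diketone arm axial, which decides which ester becomes C9 and sets C1 as (S), while C5 (S) is locked because only a cis-1,3-diaxial pair can bridge, and this places the prenyl group exo. The step needs site selectivity (C5 before C3, carbon before oxygen), group selectivity between the two esters and survival of the C9 ketone; the first is secured by the dianion (C5 carries the only γ-hydrogen and both closures are six-membered), the second by the C7 substituent together with retro-Claisen return of any trans-configured monocycle through lithium methoxide, and the third by the final enolate, which shields the trione from alkoxide.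

Step 12
Reactants: 18
Product: 19 (1S,5S,7R)-3-(3,4-dihydroxybenzoyl)-1,5-bis[(2E)-3,7-dimethylocta-2,6-dien-1-yl]-4-hydroxy-8,8-dimethyl-7-(3-methylbut-2-en-1-yl)bicyclo[3.3.1]non-3-ene-2,9-dione (CNP0178719.1)
Conditions: Bu4NF (2.5 equiv), AcOH (2.5 equiv), THF, 0 °C → rt, under argon
Reagents that add atoms: none
Why: Fluoride cleaves the two aryl silyl ethers (desilylation), and buffering with acetic acid keeps the catechol from air oxidation and avoids the strong acid that would cyclise the enol onto a prenyl group; no stereocentre is touched.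

**Compound list**

1 | (4S)-3-acetyl-4-benzyl-1,3-oxazolidin-2-one | CC(=O)N1[C@@H](Cc2ccccc2)COC1=O | starting material
2 | dimethyl 2-(propan-2-ylidene)propanedioate (dimethyl isopropylidenemalonate) | COC(=O)C(=C(C)C)C(=O)OC | starting material
3 | dimethyl 2-{4-[(4S)-4-benzyl-2-oxo-1,3-oxazolidin-3-yl]-2-methyl-4-oxobutan-2-yl}propanedioate | COC(=O)C(C(=O)OC)C(C)(C)CC(=O)N1[C@@H](Cc2ccccc2)COC1=O | intermediate
4 | geranyl bromide, (2E)-1-bromo-3,7-dimethylocta-2,6-diene | BrC/C=C(\C)CCC=C(C)C | starting material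
5 | dimethyl 2-{4-[(4S)-4-benzyl-2-oxo-1,3-oxazolidin-3-yl]-2-methyl-4-oxobutan-2-yl}-2-[(2E)-3,7-dimethylocta-2,6-dien-1-yl]propanedioate | COC(=O)C(C/C=C(\C)CCC=C(C)C)(C(=O)OC)C(C)(C)CC(=O)N1[C@@H](Cc2ccccc2)COC1=O | intermediate
6 | prenyl bromide, 1-bromo-3-methylbut-2-ene | BrCC=C(C)C | starting material
7 | dimethyl 2-[(3S)-3-{[(4S)-4-benzyl-2-oxo-1,3-oxazolidin-3-yl]carbonyl}-2,6-dimethylhept-5-en-2-yl]-2-[(2E)-3,7-dimethylocta-2,6-dien-1-yl]propanedioate | COC(=O)C(C/C=C(\C)CCC=C(C)C)(C(=O)OC)C(C)(C)[C@H](CC=C(C)C)C(=O)N1[C@@H](Cc2ccccc2)COC1=O | intermediate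
8 | dimethyl 2-[(2E)-3,7-dimethylocta-2,6-dien-1-yl]-2-{(3S)-3-[(ethylsulfanyl)carbonyl]-2,6-dimethylhept-5-en-2-yl}propanedioate | CCSC(=O)[C@@H](CC=C(C)C)C(C)(C)C(C/C=C(\C)CCC=C(C)C)(C(=O)OC)C(=O)OC | intermediate
9 | dimethyl 2-[(2E)-3,7-dimethylocta-2,6-dien-1-yl]-2-[(3S)-3-formyl-2,6-dimethylhept-5-en-2-yl]propanedioate | O=C[C@@H](CC=C(C)C)C(C)(C)C(C/C=C(\C)CCC=C(C)C)(C(=O)OC)C(=O)OC | intermediate
10 | methyl (triphenyl-λ5-phosphanylidene)acetate | COC(=O)C=P(c1ccccc1)(c1ccccc1)c1ccccc1 | starting material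
11 | dimethyl 2-[(2E)-3,7-dimethylocta-2,6-dien-1-yl]-2-{(3R)-3-[(1E)-3-methoxy-3-oxoprop-1-en-1-yl]-2,6-dimethylhept-5-en-2-yl}propanedioate | COC(=O)/C=C/[C@@H](CC=C(C)C)C(C)(C)C(C/C=C(\C)CCC=C(C)C)(C(=O)OC)C(=O)OC | intermediate
12 | dimethyl 2-[(2E)-3,7-dimethylocta-2,6-dien-1-yl]-2-[(3S)-3-(3-methoxy-3-oxopropyl)-2,6-dimethylhept-5-en-2-yl]propanedioate | COC(=O)CC[C@@H](CC=C(C)C)C(C)(C)C(C/C=C(\C)CCC=C(C)C)(C(=O)OC)C(=O)OC | intermediate
13 | 1-(3,4-dihydroxyphenyl)ethan-1-one | CC(=O)c1ccc(O)c(O)c1 | starting material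
14 | 1-{3,4-bis[tri(propan-2-yl)silyloxy]phenyl}ethan-1-one | CC(=O)c1ccc(O[Si](C(C)C)(C(C)C)C(C)C)c(O[Si](C(C)C)(C(C)C)C(C)C)c1 | intermediate
15 | dimethyl 2-[(3S)-3-(5-{3,4-bis[tri(propan-2-yl)silyloxy]phenyl}-3,5-dioxopentyl)-2,6-dimethylhept-5-en-2-yl]-2-[(2E)-3,7-dimethylocta-2,6-dien-1-yl]propanedioate | O=C(CC(=O)CC[C@@H](CC=C(C)C)C(C)(C)C(C/C=C(\C)CCC=C(C)C)(C(=O)OC)C(=O)OC)c1ccc(O[Si](C(C)C)(C(C)C)C(C)C)c(O[Si](C(C)C)(C(C)C)C(C)C)c1 | intermediate
16 | dimethyl 2-[(3R)-3-{5-{3,4-bis[tri(propan-2-yl)silyloxy]phenyl}-2-[(2E)-3,7-dimethylocta-2,6-dien-1-yl]-3,5-dioxopentyl}-2,6-dimethylhept-5-en-2-yl]-2-[(2E)-3,7-dimethylocta-2,6-dien-1-yl]propanedioate (both epimers at C5) | O=C(CC(=O)C(C/C=C(\C)CCC=C(C)C)C[C@@H](CC=C(C)C)C(C)(C)C(C/C=C(\C)CCC=C(C)C)(C(=O)OC)C(=O)OC)c1ccc(O[Si](C(C)C)(C(C)C)C(C)C)c(O[Si](C(C)C)(C(C)C)C(C)C)c1 | intermediate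
17 | methyl (1S,3S,5R)-3-(3-{3,4-bis[tri(propan-2-yl)silyloxy]phenyl}-3-oxopropanoyl)-1,3-bis[(2E)-3,7-dimethylocta-2,6-dien-1-yl]-6,6-dimethyl-5-(3-methylbut-2-en-1-yl)-2-oxocyclohexane-1-carboxylate | CC(C)=CCC/C(C)=C/C[C@@]1(C(=O)CC(=O)c2ccc(O[Si](C(C)C)(C(C)C)C(C)C)c(O[Si](C(C)C)(C(C)C)C(C)C)c2)C[C@@H](CC=C(C)C)C(C)(C)[C@](C/C=C(\C)CCC=C(C)C)(C(=O)OC)C1=O | intermediate (not isolated)
18 | (1S,5S,7R)-3-{3,4-bis[tri(propan-2-yl)silyloxy]benzoyl}-1,5-bis[(2E)-3,7-dimethylocta-2,6-dien-1-yl]-4-hydroxy-8,8-dimethyl-7-(3-methylbut-2-en-1-yl)bicyclo[3.3.1]non-3-ene-2,9-dione | CC(C)=CCC/C(C)=C/C[C@]12C[C@@H](CC=C(C)C)C(C)(C)[C@](C/C=C(\C)CCC=C(C)C)(C(=O)C(C(=O)c3ccc(O[Si](C(C)C)(C(C)C)C(C)C)c(O[Si](C(C)C)(C(C)C)C(C)C)c3)=C1O)C2=O | intermediate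
19 | (1S,5S,7R)-3-(3,4-dihydroxybenzoyl)-1,5-bis[(2E)-3,7-dimethylocta-2,6-dien-1-yl]-4-hydroxy-8,8-dimethyl-7-(3-methylbut-2-en-1-yl)bicyclo[3.3.1]non-3-ene-2,9-dione (CNP0178719.1) | CC(C)=CCC/C(C)=C/C[C@]12C[C@@H](CC=C(C)C)C(C)(C)[C@](C/C=C(\C)CCC=C(C)C)(C(=O)C(C(=O)c3ccc(O)c(O)c3)=C1O)C2=O | target

**Step count**

Total step count: 12. Longest linear sequence: 11 (steps 1–7 and 9–12; step 8 is a one-step side branch).

**Steps most likely to fail**

1. Step 11 (proposed new method). What may go wrong:
 - the first Claisen closure may select the wrong ester or the wrong enolate face, giving a trans arrangement of diketone arm and residual ester that cannot bridge;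
 - the second closure may stall at 17 or drift to O-acylation;
 - methoxide may open the non-enolisable C9 ketone by retro-Claisen cleavage.

 Fallback with known reactions, setting out from 12 and returning at 18. 12 is closed with KOt-Bu in THF by a classical Dieckmann condensation (C5 ester enolate onto one malonate ester; the product is enolisable, so the equilibrium is driven) to the cyclic β-keto diester F1. Reversible closure should leave the C1 ester axial and trans to the equatorial C7 prenyl group. C-Geranylation of its enolate with 4 (K2CO3, acetone, reflux), from the face away from the axial C1 ester, should give the cis-1,3-diester F2. Condensation of F2 with an excess of the lithium enolate of 14 (THF, rt to 50 °C) bridges the two esters through C3 and should give 18. This is two successive Claisen acylations of one methyl group, the reaction that turns phthalates and methyl ketones into 2-acylindane-1,3-diones.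

2. Step 10. What may go wrong: the C5 carbanion of the dianion may attack a malonate ester in its own molecule before it meets geranyl bromide, or proton transfer may lead to double alkylation.

 Fallback setting out from 9 and returning at 16. 9 is condensed with Meldrum's acid and reduced in the same flask by Hantzsch ester (L-proline, EtOH, rt) to the 5-alkyl Meldrum's acid F3. K2CO3 and 4 in DMF geranylate its acidic C5 position to the 5,5-dialkyl Meldrum's acid F4. Methanol at reflux opens the dioxanedione to the malonic half ester F5, which loses CO2 on heating in pyridine to the α-geranyl methyl ester F6. Crossed Claisen condensation of F6 with the lithium enolate of 14, as in step 9, should give 16. In this order C5 is alkylated as a carbonate-generated, doubly stabilised anion that cannot acylate itself.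

3. Step 3. What may go wrong: slow alkylation of a neopentyl-type enolate flanked by two quaternary carbons, loss of ketene from the sodium enolate on warming, and eroded facial selectivity.

 Fallback setting out from 2 and returning at 9 (it replaces steps 1–5). Purchased 5-methylhex-4-enal and (S)-1-amino-2-(methoxymethyl)pyrrolidine (SAMP) give the hydrazone F7. Its lithium azaenolate (LDA, THF, −78 °C) adds to 2, and the malonate enolate so formed is trapped in the same flask with 4. This should give the hydrazone F8, with C7 set by the auxiliary in the (S) sense expected for SAMP-hydrazone alkylations. Two-phase cleavage with aqueous oxalic acid releases aldehyde 9 and the auxiliary.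

Further compounds
F1 | step 11 | dimethyl (1S,5R)-1-[(2E)-3,7-dimethylocta-2,6-dien-1-yl]-6,6-dimethyl-5-(3-methylbut-2-en-1-yl)-2-oxocyclohexane-1,3-dicarboxylate (C3 epimers and enol) | COC(=O)C1C[C@@H](CC=C(C)C)C(C)(C)[C@](C/C=C(\C)CCC=C(C)C)(C(=O)OC)C1=O
F2 | step 11 | dimethyl (1R,3S,5R)-1,3-bis[(2E)-3,7-dimethylocta-2,6-dien-1-yl]-4,4-dimethyl-5-(3-methylbut-2-en-1-yl)-2-oxocyclohexane-1,3-dicarboxylate | COC(=O)[C@]1(C/C=C(\C)CCC=C(C)C)C[C@@H](CC=C(C)C)C(C)(C)[C@](C/C=C(\C)CCC=C(C)C)(C(=O)OC)C1=O
F3 | step 10 | dimethyl 2-[(2E)-3,7-dimethylocta-2,6-dien-1-yl]-2-{(3R)-3-[(2,2-dimethyl-4,6-dioxo-1,3-dioxan-5-yl)methyl]-2,6-dimethylhept-5-en-2-yl}propanedioate | CC1(C)OC(=O)C(C[C@@H](CC=C(C)C)C(C)(C)C(C/C=C(\C)CCC=C(C)C)(C(=O)OC)C(=O)OC)C(=O)O1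
F4 | step 10 | dimethyl 2-[(2E)-3,7-dimethylocta-2,6-dien-1-yl]-2-{(3R)-3-({5-[(2E)-3,7-dimethylocta-2,6-dien-1-yl]-2,2-dimethyl-4,6-dioxo-1,3-dioxan-5-yl}methyl)-2,6-dimethylhept-5-en-2-yl}propanedioate | CC1(C)OC(=O)C(C/C=C(\C)CCC=C(C)C)(C[C@@H](CC=C(C)C)C(C)(C)C(C/C=C(\C)CCC=C(C)C)(C(=O)OC)C(=O)OC)C(=O)O1
F5 | step 10 | malonic half ester from methanolysis of F4: monomethyl propanedioate carrying on C2 a geranyl group and the CH2–C7H(prenyl)–CMe2–C(geranyl)(CO2Me)2 chain, (7R), both epimers at the new quaternary carbon | COC(=O)C(C/C=C(\C)CCC=C(C)C)(C[C@@H](CC=C(C)C)C(C)(C)C(C/C=C(\C)CCC=C(C)C)(C(=O)OC)C(=O)OC)C(=O)O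
F6 | step 10 | dimethyl 2-[(2E)-3,7-dimethylocta-2,6-dien-1-yl]-2-{(3R)-3-[(4E)-2-(methoxycarbonyl)-5,9-dimethyldeca-4,8-dien-1-yl]-2,6-dimethylhept-5-en-2-yl}propanedioate (both epimers at C5) | COC(=O)C(C/C=C(\C)CCC=C(C)C)C[C@@H](CC=C(C)C)C(C)(C)C(C/C=C(\C)CCC=C(C)C)(C(=O)OC)C(=O)OC
F7 | step 3 | (2S)-2-(methoxymethyl)-N-[(1E)-5-methylhex-4-en-1-ylidene]pyrrolidin-1-amine | CC(C)=CCC/C=N/N1CCC[C@H]1COC
F8 | step 3 | dimethyl 2-[(2E)-3,7-dimethylocta-2,6-dien-1-yl]-2-[(3S)-3-{(E)-[(2S)-2-(methoxymethyl)pyrrolidin-1-yl]iminomethyl}-2,6-dimethylhept-5-en-2-yl]propanedioate | COC[C@@H]1CCCN1/N=C/[C@@H](CC=C(C)C)C(C)(C)C(C/C=C(\C)CCC=C(C)C)(C(=O)OC)C(=O)OC
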